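The route rests on cutting cyclohexane ring A (C1, C10–C14) across C10–C1 and C13–C14. This retro-[4+2] also opens tetrahydrofuran ring B at its fusion bond. It exploits two features: the C2–O–C9 ether, a ready three-atom tether, and the C11 oxygen, which sits 1,4 to C14. In the forward sense, soft enolisation of an open-chain β-alkoxy isopropenyl ketone gives a 2-silyloxydiene that adds to a tethered (E)-enamide. This closes rings A and B and sets C1, C10 and C14 in one operation. The precursor is an acyclic bis-allylic ether built from nerol, an iodo-enal and a silyl dienol ether. Oxepane C and oxonene D follow, the latter by Nozaki–Hiyama–Kishi closure.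

Key step: step 9

Numbering used (remark on the chemistry): C11 = acetoxy-bearing ring carbon; C12 = its CH(CH3) neighbour; C13 = ring CH2; C14 = ring CH carrying the C15(H)(C17H3)–C16H2–O arm; C1 and C10 = the A/B fusion carbons (C1 next to C14, C10 next to C11); C2 (on C1) and C9 (on C10) = the two O–CH carbons of ring B; C3 = quaternary O–C(CH3); C4, C5 = CH2; C6 = carbinol carbon; C7=C8 = the Z alkene; O1, O2, O3 = the oxygens on C1, C2, C3 of the nerol-derived part.

Step 1
Reactants: 1 but-2-yn-1-ol
Product: 3 (Z)-3-iodobut-2-en-1-ol, via alkenylaluminate 2 (not isolated)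
Conditions: NaAlH2(OCH2CH2OMe)2, THF, 0 °C to rt; then I2, THF, −78 to 0 °C
Reagents that add atoms: iodine, II
Why: Hydroxyl-directed trans-hydroalumination places aluminium on the distal alkyne carbon inside a five-membered alkoxyaluminate, and iodinolysis with retention gives the alkene with iodine cis to the CH2OH group (hydroalumination–iodination), which fixes the later C7=C8 geometry.

Step 2
Reactants: 3 (Z)-3-iodobut-2-en-1-ol
Product: 4 (Z)-3-iodobut-2-enal
Conditions: MnO2, CH2Cl2, rt, dark
Reagents that add atoms: none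
Why: Heterogeneous allylic alcohol oxidation with MnO2 is neutral and should leave the Z-iodoalkene unchanged.

Step 3
Reactants: 5 3-methylbut-3-en-2-one
Product: 6 3-methyl-2-(trimethylsilyloxy)buta-1,3-diene
Conditions: TMSOTf, Et3N, Et2O, 0 °C
Reagents that add atoms: trimethylsilyl triflate, C[Si](C)(C)OS(=O)(=O)C(F)(F)F
Why: Soft enolisation (silyl triflate/amine) can only deprotonate the methyl group, so a single cross-conjugated silyl dienol ether is formed.

Step 4
Reactants: 7 nerol
Product: 8 (2S,3R)-2,3-epoxynerol
Conditions: Ti(OiPr)4 (cat.), L-(+)-diethyl tartrate (cat.), tBuOOH, 4 Å molecular sieves, CH2Cl2, −20 °C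
Reagents that add atoms: tert-butyl hydroperoxide, CC(C)(C)OO
Why: Sharpless asymmetric epoxidation oxidises only the allylic alcohol alkene, and the L-(+)-tartrate ligand sets C2 as S and C3 as R.

Step 5
Reactants: 8 (2S,3R)-2,3-epoxynerol
Product: 9 (2S,3S)-3,7-dimethyloct-6-ene-1,2,3-triol
Conditions: HClO4 (cat.), THF/H2O, 0 °C
Reagents that add atoms: water, O
Why: Acid-catalysed epoxide hydrolysis brings water onto the tertiary carbon C3 in a borderline SN2 opening with inversion (C3 becomes S, C2 is untouched), and this anti addition to the Z alkene of nerol gives the C2/C3 relationship of the target.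

Step 6
Reactants: 9 (2S,3S)-3,7-dimethyloct-6-ene-1,2,3-triol
Product: 10 tris(trimethylsilyl) ether of triol 9
Conditions: N-(trimethylsilyl)imidazole, CH2Cl2, rt
Reagents that add atoms: N-(trimethylsilyl)imidazole, C[Si](C)(C)n1ccnc1
Why: Exhaustive O-silylation prepares O1 and O2 for silyl-transfer acetalisation and masks the tertiary O3 under neutral conditions.

Step 7
Reactants: 10 tris(trimethylsilyl) ether of triol 9; 4 (Z)-3-iodobut-2-enal; 6 3-methyl-2-(trimethylsilyloxy)buta-1,3-diene
Product: 13 hydroxy ketone (open-chain C2–O–C9 ether), via dioxolane 11 (not isolated), via silyl ether 12 (not isolated)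
Conditions: 10 + 4, TMSOTf (cat.), CH2Cl2, −78 °C; then 6, −78 to −60 °C; pyridine quench; aq citric acid, THF, 0 °C
Reagents that add atoms: none
Why: Noyori acetalisation ties the primary and secondary silyl ethers to the enal as a dioxolane (the hindered tertiary silyl ether stays out), TMSOTf then silylates the less hindered O1 and opens the ring to the E-oxocarbenium ion on O2, and Mukaiyama-type attack by C10 of the enol silane anti to the fully substituted C3 in the H2-eclipsed conformer should set C9 with C3 and C8 on the same side of the future tetrahydrofuran.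

Step 8
Reactants: 13 hydroxy ketone
Product: 15 (E)-Weinreb enamide, via aldehyde 14 (not isolated)
Conditions: Dess–Martin periodinane, NaHCO3, CH2Cl2, 0 °C to rt; then Ph3P=CHC(O)N(OMe)Me, rt (one pot)
Reagents that add atoms: N-methoxy-N-methyl-2-(triphenylphosphoranylidene)acetamide, CON(C)C(=O)C=P(c1ccccc1)(c1ccccc1)c1ccccc1
Why: Dess–Martin oxidation with in situ Wittig olefination by a stabilised ylide avoids handling the epimerisable α-alkoxy aldehyde, gives the E alkene, and installs a dienophile carbonyl that cannot be enolised in the next step.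

Step 9
Reactants: 15 (E)-Weinreb enamide
Product: 17 cis-fused hexahydroisobenzofuran cycloadduct, via silyloxydiene 16 (not isolated)
Conditions: TBSOTf, Et3N, toluene, −78 to 0 °C; cold aq NaHCO3 wash; then toluene (high dilution), BHT (cat.), Et3N (trace), 95 °C
Reagents that add atoms: tert-butyldimethylsilyl triflate, CC(C)(C)[Si](C)(C)OS(=O)(=O)C(F)(F)F
Why: Soft enolisation at the only enolisable position (C10) gives the (Z)-2-silyloxydiene 16, which on heating undergoes a concerted but asynchronous, normal-demand type 1 intramolecular Diels–Alder reaction in which the nucleophilic terminus C10 bonds to the enamide β-carbon C1 and C13 bonds to C14. The closest known reaction type is the thermal cycloaddition of ether-tethered 2-silyloxy- or 2-alkoxydienes to enoates and enones that builds hydroisobenzofurans. Ring A (cyclohexene) closes by the [4+2] union itself, and ring B (tetrahydrofuran) closes through the three-atom C9–O–C2 tether, a 5-exo mode for the leading C10–C1 bond. C14 follows from the E geometry of the dienophile (C2 and C15 trans), the C10 face from allylic 1,3-strain between the Z-silyloxy group and C9 (H9 eclipsed, tether oxygen on the reacting face, iodoalkenyl group outside), and the C1 face from the fully substituted C3, which must point away from the diene. Only the tether-endo, carbonyl-exo transition state meets both demands, so the cis C1–C10 fusion with C3 and C8 on the convex face should prevail over the trans-fused mode, which would press C3 against H10 and H14. Regiochemistry is fixed by the tether and matched electronically (C11–O para to C14), periselectivity rests on the inertness of the prenyl and iodoalkene units, and amine buffering suppresses ionisation of the doubly allylic C9–O bond.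

Step 10
Reactants: 17 cycloadduct
Product: 18 C15 methyl ketone
Conditions: MeMgBr, THF, −20 to 0 °C; aq NH4Cl
Reagents that add atoms: methylmagnesium bromide, C[Mg]Br
Why: Weinreb ketone synthesis stops at the ketone through the chelated tetrahedral intermediate, while the enol silane, silyl ether and alkenyl iodide are inert to MeMgBr at this temperature and the equatorial C14 substituent is the stable epimer.

Step 11
Reactants: 18 C15 methyl ketone
Product: 19 C14 isopropenyl compound
Conditions: Ph3PCH3Br (slight excess), NaN(SiMe3)2, THF, 0 °C to rt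
Reagents that add atoms: methyltriphenylphosphonium bromide, C[P+](c1ccccc1)(c1ccccc1)c1ccccc1.[Br-]
Why: Wittig methylenation reaches only C15 because the C11 carbonyl is still masked as its enol silane, and keeping the phosphonium salt in excess leaves no free base to attack the alkenyl iodide.

Step 12
Reactants: 19 C14 isopropenyl compound
Product: 21 primary alcohol (C16–OH), via organoborane 20 (not isolated)
Conditions: 9-BBN, THF, 0 °C to rt; then aq NaOH, H2O2, 0 °C
Reagents that add atoms: hydrogen peroxide, OO
Why: Hydroboration–oxidation with 9-BBN selects the 1,1-disubstituted alkene over the prenyl, iodoalkene and tetrasubstituted enol silane units, and in the conformer with H14 eclipsing C15=C16 the face turned toward C1/C2 is blocked, so hydride delivery from the C13 side should give 15R.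

Step 13
Reactants: 21 primary alcohol
Product: 22 keto diol (C11 ketone, C12 methyl syn to C9)
Conditions: HF·pyridine, pyridine, THF, −20 to 0 °C; crude product used at once
Reagents that add atoms: none
Why: Acid-mediated ketonisation of the silyl enol ether is a kinetic C-protonation that should come from the convex face, anti to the pseudo-axial C9 substituent on C10, giving the less stable 12R epimer required, while fluoride also frees O3.

Step 14
Reactants: 22 keto diol
Product: 23 triol (C11–OH, C16–OH, O3–H)
Conditions: NaBH4, MeOH, −40 to −20 °C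
Reagents that add atoms: none
Why: Borohydride reduction from the convex face (the other face is flanked by C9 and the C12 methyl group or by axial C2 in either chair) puts the C11 oxygen syn to C9 and the methyl group (11R), and the low temperature avoids epimerisation at C12.

Step 15
Reactants: 23 triol
Product: 25 oxepane alcohol (rings A, B, C), via triflate 24 (not isolated)
Conditions: Tf2O (1 equiv), 2,6-lutidine, CH2Cl2, −78 °C to rt
Reagents that add atoms: none
Why: The primary alcohol is triflated selectively over the hindered secondary and tertiary hydroxyls, and the C3 hydroxyl then displaces the triflate in a Williamson-type 7-exo-tet closure favoured by the trans-diequatorial C2/C15 arrangement on ring A.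

Step 16
Reactants: 25 oxepane alcohol
Product: 26 C11 acetate
Conditions: Ac2O, DMAP (cat.), pyridine, CH2Cl2, rt
Reagents that add atoms: acetic anhydride, CC(=O)OC(C)=O
Why: DMAP-catalysed acylation acetylates the only remaining hydroxyl group with retention at C11.

Step 17
Reactants: 26 C11 acetate
Product: 28 C6 aldehyde, via ozonide 27 (not isolated)
Conditions: O3 (titrated), CH2Cl2, −78 °C; then Me2S, −78 °C to rt
Reagents that add atoms: ozone, [O-][O+]=O
Why: Ozonolysis cleaves the electron-rich trisubstituted prenyl alkene much faster than the electron-poor iodoalkene, and reductive work-up unmasks the C6 aldehyde carried as the nerol terminus.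

Step 18
Reactants: 28 C6 aldehyde
Product: 29 target CNP0289966.2
Conditions: CrCl2 (excess), NiCl2 (cat.), DMSO/THF, high dilution, rt
Reagents that add atoms: none
Why: In the intramolecular Nozaki–Hiyama–Kishi reaction zerovalent nickel inserts into the C–I bond, transmetalation gives an alkenyl species of trivalent chromium that keeps the Z geometry and adds chemoselectively to the aldehyde beside the acetate, the rigid A/B/C template holds both arms on the convex face of ring B for nine-membered closure, and attack on the aldehyde conformer with its oxygen turned outward is expected to give 6R.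

Compound list
1 | but-2-yn-1-ol | CC#CCO | starting material
2 | sodium cyclic alkenyl(alkoxy)bis(2-methoxyethoxy)aluminate | CC1=CCO[Al-]1(OCCOC)OCCOC.[Na+] | intermediate
3 | (Z)-3-iodobut-2-en-1-ol | C/C(I)=C/CO | intermediate
4 | (Z)-3-iodobut-2-enal | C/C(I)=C/C=O | intermediate
5 | 3-methylbut-3-en-2-one | CC(=O)C(C)=C | starting material
6 | 3-methyl-2-(trimethylsilyloxy)buta-1,3-diene | C=C(O[Si](C)(C)C)C(C)=C | intermediate
7 | nerol, (Z)-3,7-dimethylocta-2,6-dien-1-ol | CC(C)=CCC/C(C)=C\CO | starting material
8 | (2S,3R)-2,3-epoxynerol | OC[C@@H]1O[C@]1(C)CCC=C(C)C | intermediate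
9 | (2S,3S)-3,7-dimethyloct-6-ene-1,2,3-triol | OC[C@H](O)[C@@](C)(O)CCC=C(C)C | intermediate
10 | (2S,3S)-1,2,3-tris(trimethylsilyloxy)-3,7-dimethyloct-6-ene | C[Si](C)(C)OC[C@H](O[Si](C)(C)C)[C@@](C)(O[Si](C)(C)C)CCC=C(C)C | intermediate
11 | O1,O2-dioxolane acetal of 4 (acetal carbon = C9, both epimers), O3–TMS | C/C(I)=C/C1OC[C@H](O1)[C@@](C)(O[Si](C)(C)C)CCC=C(C)C | intermediate
12 | O1-trimethylsilyl ether of 13 | C[Si](C)(C)OC[C@H](O[C@@H](/C=C(/C)I)CC(=O)C(C)=C)[C@@](C)(O[Si](C)(C)C)CCC=C(C)C | intermediate
13 | (5R,6Z)-5-{[(2S,3S)-1-hydroxy-3,7-dimethyl-3-(trimethylsilyloxy)oct-6-en-2-yl]oxy}-7-iodo-2-methylocta-1,6-dien-3-one | OC[C@H](O[C@@H](/C=C(/C)I)CC(=O)C(C)=C)[C@@](C)(O[Si](C)(C)C)CCC=C(C)C | intermediate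
14 | C1 aldehyde of 13 (stereocentres unchanged) | O=C[C@H](O[C@@H](/C=C(/C)I)CC(=O)C(C)=C)[C@@](C)(O[Si](C)(C)C)CCC=C(C)C | intermediate
15 | (E)-C1=C14 Weinreb enamide with the C11 isopropenyl ketone | CON(C)C(=O)/C=C/[C@H](O[C@@H](/C=C(/C)I)CC(=O)C(C)=C)[C@@](C)(O[Si](C)(C)C)CCC=C(C)C | intermediate
16 | tetraene: (Z)-C10=C11 TBS dienol ether of 15 | CON(C)C(=O)/C=C/[C@H](O[C@@H](/C=C(/C)I)/C=C(\O[Si](C)(C)C(C)(C)C)C(C)=C)[C@@](C)(O[Si](C)(C)C)CCC=C(C)C | intermediate
17 | cycloadduct: hexahydroisobenzofuran, H1/H10 cis, H14 trans to H1, C3 and C8 groups anti to ring A, C11=C12 TBS enol ether, C14 Weinreb amide | CC1=C(O[Si](C)(C)C(C)(C)C)[C@@H]2[C@H]([C@@H](C1)C(=O)N(C)OC)[C@H](O[C@H]2/C=C(/C)I)[C@@](C)(O[Si](C)(C)C)CCC=C(C)C | intermediate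
18 | C14 acetyl analogue of 17 | CC1=C(O[Si](C)(C)C(C)(C)C)[C@@H]2[C@H]([C@@H](C1)C(C)=O)[C@H](O[C@H]2/C=C(/C)I)[C@@](C)(O[Si](C)(C)C)CCC=C(C)C | intermediate
19 | C14 isopropenyl analogue of 17 | CC1=C(O[Si](C)(C)C(C)(C)C)[C@@H]2[C@H]([C@@H](C1)C(C)=C)[C@H](O[C@H]2/C=C(/C)I)[C@@](C)(O[Si](C)(C)C)CCC=C(C)C | intermediate
20 | B-(C16-alkyl)-9-borabicyclo[3.3.1]nonane, 15S | CC1=C(O[Si](C)(C)C(C)(C)C)[C@@H]2[C@H]([C@@H](C1)[C@@H](C)CB3C4CCCC3CCC4)[C@H](O[C@H]2/C=C(/C)I)[C@@](C)(O[Si](C)(C)C)CCC=C(C)C | intermediate
21 | C16 primary alcohol, 15R, enol silane and O3–TMS intact | CC1=C(O[Si](C)(C)C(C)(C)C)[C@@H]2[C@H]([C@@H](C1)[C@@H](C)CO)[C@H](O[C@H]2/C=C(/C)I)[C@@](C)(O[Si](C)(C)C)CCC=C(C)C | intermediate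
22 | keto diol: C11 ketone, 12R methyl, C16–OH, C3–OH | C[C@H]1C(=O)[C@@H]2[C@H]([C@@H](C1)[C@@H](C)CO)[C@H](O[C@H]2/C=C(/C)I)[C@@](C)(O)CCC=C(C)C | intermediate
23 | triol: 11R alcohol, C16–OH, C3–OH | C[C@H]1[C@@H](O)[C@@H]2[C@H]([C@@H](C1)[C@@H](C)CO)[C@H](O[C@H]2/C=C(/C)I)[C@@](C)(O)CCC=C(C)C | intermediate
24 | C16 triflate of 23 | C[C@H]1[C@@H](O)[C@@H]2[C@H]([C@@H](C1)[C@@H](C)COS(=O)(=O)C(F)(F)F)[C@H](O[C@H]2/C=C(/C)I)[C@@](C)(O)CCC=C(C)C | intermediate
25 | tricyclic oxepane alcohol (rings A, B, C; C11–OH) | C[C@H]1[C@@H](O)[C@@H]2[C@@H]3[C@@H](C1)[C@@H](C)CO[C@@](C)(CCC=C(C)C)[C@H]3O[C@H]2/C=C(/C)I | intermediate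
26 | C11 acetate of 25 | C[C@H]1[C@@H](OC(C)=O)[C@@H]2[C@@H]3[C@@H](C1)[C@@H](C)CO[C@@](C)(CCC=C(C)C)[C@H]3O[C@H]2/C=C(/C)I | intermediate
27 | secondary ozonide of the prenyl alkene of 26 | C[C@H]1[C@@H](OC(C)=O)[C@@H]2[C@@H]3[C@@H](C1)[C@@H](C)CO[C@@](C)(CCC4OOC(C)(C)O4)[C@H]3O[C@H]2/C=C(/C)I | intermediate
28 | C6 aldehyde with the (Z)-C7 alkenyl iodide | C[C@H]1[C@@H](OC(C)=O)[C@@H]2[C@@H]3[C@@H](C1)[C@@H](C)CO[C@@](C)(CCC=O)[C@H]3O[C@H]2/C=C(/C)I | intermediate
29 | CNP0289966.2 (1S,2S,3S,6R,7Z,9S,10R,11R,12R,14S,15R in the numbering above) | CC(=O)O[C@H]1[C@@H]2[C@@H]3[C@@H](C[C@H]1C)[C@@H](C)CO[C@@]1(C)CC[C@@H](O)/C(C)=C\[C@@H]2O[C@@H]31 | target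

Total step count: 18. Longest linear sequence: 15 steps (steps 4–18, from nerol).

Steps most likely to fail

Step 7. What may go wrong:
- low facial discrimination in the attack on the open oxocarbenium ion;
- cleavage of the acetal at the wrong oxygen;
- acid-induced drift of the iodoalkene from Z to E.

The fallback replaces substrate control by auxiliary control. It sets out from 10 and 4 and returns at 13. Dioxolane 11 is made as above but isolated. It is then opened with the chlorotitanium enolate of N-acetyl-4-isopropyl-1,3-thiazolidine-2-thione (TiCl4, iPr2NEt, then SnCl4, CH2Cl2, −78 °C). This chiral acetate enolate is known to add to acetals with strong induction, and the enantiomer that gives the drawn C9 configuration is taken. The product is the β-alkoxy acyl thiazolidinethione F1. MeNHOMe·HCl with imidazole displaces the auxiliary to give the Weinreb amide F2. Excess isopropenylmagnesium bromide (THF, 0 °C) then gives hydroxy ketone 13.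

Step 9. What may go wrong:
- competition from the carbonyl-endo mode, which leads to trans fusion;
- loss of the alkoxide from C9 before the cycloaddition occurs.

The fallback turns the endo preference to advantage with a Z dienophile and corrects C14 afterwards. It sets out from 13 and returns at 18. Oxidation as in step 8 gives 14. A Still–Gennari-type olefination follows, using bis(2,2,2-trifluoroethyl) [2-(methoxy(methyl)amino)-2-oxoethyl]phosphonate, KN(SiMe3)2 and 18-crown-6 in THF at −78 °C, and gives the (Z)-enamide F3. TBSOTf/Et3N converts it into the tetraene F4. Allylic 1,3-strain now fixes both C2 and C9, and the carbonyl-endo and tether-endo demands coincide. Heating should therefore give the cis-fused 14-epi cycloadduct F5. MeMgBr gives the 14-epi methyl ketone F6, and DBU in toluene equilibrates the acetyl group to the equatorial position, which is 18.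

Step 18. What may go wrong:
- attack on the wrong aldehyde face;
- protonolysis of the alkenylchromium species, or oligomerisation in place of nine-membered closure.

The fallback separates ring closure from the C6 configuration. It sets out from 28 and returns at 29. The closure product, obtained as the 6-epi alcohol F7 or as a mixture, is oxidised with Dess–Martin periodinane to the ring D enone F8. Corey–Bakshi–Shibata reduction ((S)-methyl oxazaborolidine, BH3·SMe2, −30 °C) then sets 6R under reagent control and gives 29.

Further compounds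
F1 | step 7 | β-alkoxy N-acyl 4-isopropyl-1,3-thiazolidine-2-thione (C11 acyl, free O1–H; auxiliary stereocentre left unspecified in the SMILES) | OC[C@H](O[C@@H](/C=C(/C)I)CC(=O)N1C(C(C)C)CSC1=S)[C@@](C)(O[Si](C)(C)C)CCC=C(C)C
F2 | step 7 | C11 Weinreb amide of the C2–O–C9 ether | OC[C@H](O[C@@H](/C=C(/C)I)CC(=O)N(C)OC)[C@@](C)(O[Si](C)(C)C)CCC=C(C)C
F3 | step 9 | (Z)-C1=C14 Weinreb enamide | CON(C)C(=O)/C=C\[C@H](O[C@@H](/C=C(/C)I)CC(=O)C(C)=C)[C@@](C)(O[Si](C)(C)C)CCC=C(C)C
F4 | step 9 | tetraene with Z dienophile and (Z)-TBS dienol ether | CON(C)C(=O)/C=C\[C@H](O[C@@H](/C=C(/C)I)/C=C(\O[Si](C)(C)C(C)(C)C)C(C)=C)[C@@](C)(O[Si](C)(C)C)CCC=C(C)C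
F5 | step 9 | 14-epi cycloadduct (C15 cis to C2) | CC1=C(O[Si](C)(C)C(C)(C)C)[C@@H]2[C@H]([C@H](C1)C(=O)N(C)OC)[C@H](O[C@H]2/C=C(/C)I)[C@@](C)(O[Si](C)(C)C)CCC=C(C)C
F6 | step 9 | 14-epi methyl ketone | CC1=C(O[Si](C)(C)C(C)(C)C)[C@@H]2[C@H]([C@H](C1)C(C)=O)[C@H](O[C@H]2/C=C(/C)I)[C@@](C)(O[Si](C)(C)C)CCC=C(C)C
F7 | step 18 | 6-epi alcohol (6S) | CC(=O)O[C@H]1[C@@H]2[C@@H]3[C@@H](C[C@H]1C)[C@@H](C)CO[C@@]1(C)CC[C@H](O)/C(C)=C\[C@@H]2O[C@@H]31
F8 | step 18 | C6 enone of ring D | CC(=O)O[C@H]1[C@@H]2[C@@H]3[C@@H](C[C@H]1C)[C@@H](C)CO[C@@]1(C)CCC(=O)/C(C)=C\[C@@H]2O[C@@H]31
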